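**Plan** (numbering used throughout: ring C1 = C=O, C2 = C‑allyl, C3 = CH, C4 = C(OMe) quaternary, C5 = C‑OMe, C6 = CH; side chain C8 = CH(CH3), C7 = CH(OAc)Ar)

- Retrosynthesis: the C7–O acetate is removed first, then the C7–H bond (ketone). The ring bonds C1–C2 and C3–C4 are then cut together, which takes out C2/C3 with the allyl group as pent‑1‑en‑4‑yne and leaves a 4‑alkyl‑3,4‑dimethoxycyclobutenone. Last, C4–C8 is cut (aldol) to methyl semisquarate and 3',4'‑dimethoxypropiophenone.
- Enabling feature: C1(=O)–C6H=C5(OMe)–C4(OMe) of the dienone is the vinylogous‑ester enone plus the former ketone carbon of a semisquarate, and C2=C3 is a terminal alkyne. The strained acyl–C(sp3) bond C1–C4 of the four‑membered ring is where the alkyne is inserted.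
- Forward: semisquarate, then convergent aldol/O‑methylation at the quaternary carbon (C4–C8), then Ni‑catalysed two‑carbon ring expansion (4 → 6), then chelation‑controlled reduction, then acetylation.
- Stereochemistry: the C4/C8 pair comes from the chelated (Z)‑enolate aldol, and C4 is carried with retention through the ring expansion. C7 is relayed from C8 and the C4–OMe group by chelation‑controlled hydride delivery. The absolute configuration is fixed by acylative kinetic resolution in the final acetylation, at the cost of half the material.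

Key step: step 3

Remark: compounds 6, 7 and 9–12 are racemic; the enantiomer drawn and named is the one that ends in 13.
Remark: in step 5 the catalyst antipode is the one that acylates the (7R)‑carbinol faster (taken here as the (−)‑form); this is to be fixed on racemic 12.
Remark: nickel species 9 and 10 are written without their ancillary ligands.

Step 1
Reactants: 1 dimethyl squarate (3,4‑dimethoxycyclobut‑3‑ene‑1,2‑dione)
Product: 3 3‑methoxycyclobut‑3‑ene‑1,2‑dione (methyl semisquarate), via 4‑hydroxy‑2,3‑dimethoxycyclobut‑2‑en‑1‑one 2 (not isolated)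
Conditions: LiAlH(OtBu)3 (1.0 equiv), THF, −78 °C; then 6 M aq. HCl, CH2Cl2, 0 °C → rt; used without storage
Reagents that add atoms: water (O)
Why: Mono‑reduction of one squarate carbonyl by a bulky hydride, then acid‑promoted ionisation of the carbinol and hydrolysis of the resulting alkoxy‑stabilised cation with loss of methanol, is the standard semisquarate preparation.

Step 2
Reactants: 4 1‑(3,4‑dimethoxyphenyl)propan‑1‑one; 3 methyl semisquarate
Product: 7 rac‑(4R)‑4‑[(2S)‑1‑(3,4‑dimethoxyphenyl)‑1‑oxopropan‑2‑yl]‑3,4‑dimethoxycyclobut‑2‑en‑1‑one, via lithium (Z)‑enolate 5 (not isolated), via lithium aldolate 6 (not isolated)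
Conditions: LDA (commercial, 1.0 equiv), THF, −78 °C; add 3 (1.1 equiv), −78 °C; then MeOTf (2 equiv), −78 → −20 °C
Reagents that add atoms: methyl trifluoromethanesulfonate (COS(=O)(=O)C(F)(F)F)
Why: Kinetic 1,2‑aldol addition of the (Z)‑lithium enolate to the ketone‑like carbonyl of 3 (the one not in vinylogous‑ester conjugation) through a Zimmerman–Traxler transition state in which lithium bridges the ketone oxygen and the neighbouring methoxy group; this puts the C(OMe)= arm axial and should set the C4/C8 pair in the required relative sense, and the tertiary alkoxide is capped in situ with MeOTf before retro‑aldol can intervene.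

Step 3
Reactants: 7 the cyclobutenone from step 2; 8 pent‑1‑en‑4‑yne
Product: 11 rac‑(4R)‑4‑[(2S)‑1‑(3,4‑dimethoxyphenyl)‑1‑oxopropan‑2‑yl]‑4,5‑dimethoxy‑2‑(prop‑2‑en‑1‑yl)cyclohexa‑2,5‑dien‑1‑one, via nickelacyclopentenone 9 (not isolated), via nickelacycloheptadienone 10 (not isolated)
Conditions: Ni(cod)2 (10 mol%), PPh3 (20 mol%), 8 (3 equiv, slow addition), toluene, 0 °C → rt
Reagents that add atoms: none
Why: Proposed new method: Ni(0) should add oxidatively to the strained acyl–C(sp3) bond C1–C4 of cyclobutenone 7 with retention at C4 (nickelacyclopentenone 9), the alkyne of 8 then inserts into the Ni–C(sp3) bond with its unsubstituted carbon bonding to the crowded quaternary carbon (nickelacycloheptadienone 10), and acyl–vinyl reductive elimination gives the dienone, so that C1, C6, C5 and C4 of the new ring come from the four‑membered ring and C2, C3 with the allyl group from the alkyne. The closest known reaction type is the Ni(0)‑catalysed [4+2] union of cyclobutenones with alkynes to phenols (and of cyclobutanones with alkynes to cyclohexenones); here the quaternary C4 cannot tautomerise, so the cyclohexa‑2,5‑dienone should be isolated as such. The six‑membered ring closes by C(acyl)–C(sp2) reductive elimination from the seven‑membered metallacycle, that is by two‑atom insertion into a ring bond and not by cyclisation of an open chain. No new stereocentre is made: C4 is carried through with retention because oxidative addition, insertion and reductive elimination are all concerted at that carbon, C8 is not touched under these neutral conditions, and working at 0–25 °C keeps 7 far below the temperature at which thermal 4π opening to a planar vinylketene would erase C4. The step needs regioselectivity (allyl‑bearing carbon next to C1=O, CH next to C4), which the steric demand of the quaternary C4 should secure, and chemoselectivity for the alkyne over the alkene of 8 and the aryl ketone, which follows from the much stronger binding of alkynes to Ni(0) and the absence of a reductant.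

Step 4
Reactants: 11 the dienone ketone from step 3
Product: 12 rac‑(4R)‑4‑[(1R,2R)‑1‑(3,4‑dimethoxyphenyl)‑1‑hydroxypropan‑2‑yl]‑4,5‑dimethoxy‑2‑(prop‑2‑en‑1‑yl)cyclohexa‑2,5‑dien‑1‑one
Conditions: Zn(BH4)2 (stock solution in Et2O), Et2O/CH2Cl2, −30 → 0 °C; aq. NH4Cl
Reagents that add atoms: none
Why: Chelation‑controlled ketone reduction: zinc bridges the C7 carbonyl and the C4 methoxy oxygen, which activates this ketone over the cross‑conjugated vinylogous‑ester carbonyl C1 and exposes the face anti to the C8 methyl group, so the 7,8‑syn carbinol should result.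

Step 5
Reactants: 12 the racemic carbinol from step 4
Product: 13 (1R,2R)‑1‑(3,4‑dimethoxyphenyl)‑2‑[(1R)‑1,2‑dimethoxy‑4‑oxo‑5‑(prop‑2‑en‑1‑yl)cyclohexa‑2,5‑dien‑1‑yl]propyl acetate (target)
Conditions: Ac2O (0.6 equiv), Et3N (0.6 equiv), (−)‑(η5‑pentaphenylcyclopentadienyl)iron 4‑(dimethylamino)pyrindinyl complex (planar‑chiral DMAP, 2 mol%), tert‑amyl alcohol, 0 °C, stopped near half conversion; chromatography
Reagents that add atoms: acetic anhydride (CC(=O)OC(C)=O)
Why: Acylative kinetic resolution of a secondary aryl alkyl carbinol with a bulky alkyl group by a planar‑chiral DMAP catalyst: only the (7R) antipode should be acetylated at a useful rate, so the acetate of the target is introduced and the enantiomers are parted in one operation, the slow antipode of 12 staying behind as the alcohol.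

**Compound list**

1 | dimethyl squarate | COC1=C(OC)C(=O)C1=O | starting material
2 | 4‑hydroxy‑2,3‑dimethoxycyclobut‑2‑en‑1‑one (racemic, not isolated) | COC1=C(OC)C(O)C1=O | intermediate
3 | 3‑methoxycyclobut‑3‑ene‑1,2‑dione (methyl semisquarate) | COC1=CC(=O)C1=O | intermediate
4 | 1‑(3,4‑dimethoxyphenyl)propan‑1‑one | CCC(=O)c1ccc(OC)c(OC)c1 | starting material
5 | lithium (Z)‑1‑(3,4‑dimethoxyphenyl)prop‑1‑en‑1‑olate (not isolated) | C/C=C(\O[Li])c1ccc(OC)c(OC)c1 | intermediate
6 | lithium aldolate of 5 and 3, rac‑(4R,2'S) (not isolated) | COC1=CC(=O)[C@@]1(O[Li])[C@H](C)C(=O)c1ccc(OC)c(OC)c1 | intermediate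
7 | rac‑(4R)‑4‑[(2S)‑1‑(3,4‑dimethoxyphenyl)‑1‑oxopropan‑2‑yl]‑3,4‑dimethoxycyclobut‑2‑en‑1‑one | COC1=CC(=O)[C@@]1(OC)[C@H](C)C(=O)c1ccc(OC)c(OC)c1 | intermediate
8 | pent‑1‑en‑4‑yne | C=CCC#C | starting material
9 | nickelacyclopentenone from C1–C4 insertion into 7 (not isolated) | COC1=CC(=O)[Ni][C@@]1(OC)[C@H](C)C(=O)c1ccc(OC)c(OC)c1 | intermediate
10 | nickelacycloheptadienone after alkyne insertion (not isolated) | C=CCC1=C[C@@](OC)([C@H](C)C(=O)c2ccc(OC)c(OC)c2)C(OC)=CC(=O)[Ni]1 | intermediate
11 | rac‑(4R)‑4‑[(2S)‑1‑(3,4‑dimethoxyphenyl)‑1‑oxopropan‑2‑yl]‑4,5‑dimethoxy‑2‑(prop‑2‑en‑1‑yl)cyclohexa‑2,5‑dien‑1‑one | C=CCC1=C[C@@](OC)([C@H](C)C(=O)c2ccc(OC)c(OC)c2)C(OC)=CC1=O | intermediate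
12 | rac‑(4R)‑4‑[(1R,2R)‑1‑(3,4‑dimethoxyphenyl)‑1‑hydroxypropan‑2‑yl]‑4,5‑dimethoxy‑2‑(prop‑2‑en‑1‑yl)cyclohexa‑2,5‑dien‑1‑one | C=CCC1=C[C@@](OC)([C@H](C)[C@@H](O)c2ccc(OC)c(OC)c2)C(OC)=CC1=O | intermediate
13 | (1R,2R)‑1‑(3,4‑dimethoxyphenyl)‑2‑[(1R)‑1,2‑dimethoxy‑4‑oxo‑5‑(prop‑2‑en‑1‑yl)cyclohexa‑2,5‑dien‑1‑yl]propyl acetate | C=CCC1=C[C@@](OC)([C@H](C)[C@@H](OC(C)=O)c2ccc(OC)c(OC)c2)C(OC)=CC1=O | target

**Count and risks**

Total step count: 5. Longest linear sequence: 5 steps (1 → 3 → 7 → 11 → 12 → 13); 4 and 8 enter convergently in steps 2 and 3.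

Steps most likely to fail:

1. Step 3 (Proposed new method). The tertiary alkylnickel in 9 may lose a β‑hydride toward C8 before the alkyne inserts, alkyne oligomerisation may outrun insertion, or C4 may lose its configuration through a planar η4‑vinylketene complex. The fallback uses known chemistry and still makes the ring by 4 → 6 expansion; it sets out from 3. Alkyne 8 is deprotonated (n‑BuLi, THF, −78 °C) to lithium pent‑4‑en‑1‑yn‑1‑ide F1, which adds to the ketone‑like carbonyl of 3 to give 4‑hydroxy‑3‑methoxy‑4‑(pent‑4‑en‑1‑yn‑1‑yl)cyclobut‑2‑en‑1‑one F2. Thermolysis (toluene or p‑xylene, 110–140 °C; Moore rearrangement by 4π opening, closure of the ketene onto the alkyne and hydrogen shift) gives 2‑methoxy‑5‑(prop‑2‑en‑1‑yl)cyclohexa‑2,5‑diene‑1,4‑dione F3. Enolate 5 then adds 1,2 at −78 °C to the C4 carbonyl of this quinone (the one not in vinylogous‑ester conjugation), under the same lithium‑bridged control as in step 2, to give the quinol rac‑(4R)‑4‑[(2S)‑1‑(3,4‑dimethoxyphenyl)‑1‑oxopropan‑2‑yl]‑4‑hydroxy‑5‑methoxy‑2‑(prop‑2‑en‑1‑yl)cyclohexa‑2,5‑dien‑1‑one F4. Methylation of the tertiary hydroxyl (MeI, Ag2O, CaSO4) brings the sequence back to the route at 11.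

2. Step 2. The C4 and C8 faces may pair wrongly if lithium does not bridge as assumed, and retro‑aldol or addition–elimination at the methoxy‑bearing carbon may occur before the alkoxide is methylated. The fallback sets out from 3 and 4 and replaces the closed enolate aldol by a Lewis‑acid addition to a ketal, so that no free aldolate is ever formed. Compound 3 is ketalised at its ketone‑like carbonyl (HC(OMe)3, MeOH, cat. TsOH) to 3,4,4‑trimethoxycyclobut‑2‑en‑1‑one F5. Enolate 5 is silylated (TMSCl, −78 °C) to (Z)‑1‑(3,4‑dimethoxyphenyl)‑1‑(trimethylsilyloxy)prop‑1‑ene F6. TMSOTf (cat., CH2Cl2, −78 °C) ionises the ketal to the 1‑methoxycyclobutenyl cation, which the silyl enol ether attacks in a Mukaiyama‑type addition through an open transition state, with the methoxy group already in place. The sequence comes back to the route at 7, the diastereomers being separated there if both form.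

3. Step 5. The rate difference between the antipodes of this hindered carbinol may be too small for the acetate to be enantiopure at useful conversion. The fallback sets out from racemic 12 and uses a covalent resolution. Esterification with (S)‑2‑methoxy‑2‑phenylacetic acid (DCC, DMAP, CH2Cl2) gives two diastereomeric esters that are separated by chromatography or crystallisation: (1R,2R)‑1‑(3,4‑dimethoxyphenyl)‑2‑[(1R)‑1,2‑dimethoxy‑4‑oxo‑5‑(prop‑2‑en‑1‑yl)cyclohexa‑2,5‑dien‑1‑yl]propyl (2S)‑2‑methoxy‑2‑phenylacetate F7 and its (1S,2S,1'S)‑carbinol diastereomer F8. Methanolysis of the first (K2CO3, MeOH) gives enantiopure 12, and ordinary acetylation (Ac2O, pyridine, DMAP) comes back to the route at 13.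

**Further compounds**

F1 | step 3 | lithium pent‑4‑en‑1‑yn‑1‑ide | [Li]C#CCC=C
F2 | step 3 | 4‑hydroxy‑3‑methoxy‑4‑(pent‑4‑en‑1‑yn‑1‑yl)cyclobut‑2‑en‑1‑one (racemic) | COC1=CC(=O)C1(O)C#CCC=C
F3 | step 3 | 2‑methoxy‑5‑(prop‑2‑en‑1‑yl)cyclohexa‑2,5‑diene‑1,4‑dione | C=CCC1=CC(=O)C(OC)=CC1=O
F4 | step 3 | rac‑(4R)‑4‑[(2S)‑1‑(3,4‑dimethoxyphenyl)‑1‑oxopropan‑2‑yl]‑4‑hydroxy‑5‑methoxy‑2‑(prop‑2‑en‑1‑yl)cyclohexa‑2,5‑dien‑1‑one | C=CCC1=C[C@@](O)([C@H](C)C(=O)c2ccc(OC)c(OC)c2)C(OC)=CC1=O
F5 | step 2 | 3,4,4‑trimethoxycyclobut‑2‑en‑1‑one | COC1=CC(=O)C1(OC)OC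
F6 | step 2 | (Z)‑1‑(3,4‑dimethoxyphenyl)‑1‑(trimethylsilyloxy)prop‑1‑ene | C/C=C(\O[Si](C)(C)C)c1ccc(OC)c(OC)c1
F7 | step 5 | (1R,2R)‑1‑(3,4‑dimethoxyphenyl)‑2‑[(1R)‑1,2‑dimethoxy‑4‑oxo‑5‑(prop‑2‑en‑1‑yl)cyclohexa‑2,5‑dien‑1‑yl]propyl (2S)‑2‑methoxy‑2‑phenylacetate | C=CCC1=C[C@@](OC)([C@H](C)[C@@H](OC(=O)[C@@H](OC)c2ccccc2)c2ccc(OC)c(OC)c2)C(OC)=CC1=O
F8 | step 5 | (1S,2S)‑1‑(3,4‑dimethoxyphenyl)‑2‑[(1S)‑1,2‑dimethoxy‑4‑oxo‑5‑(prop‑2‑en‑1‑yl)cyclohexa‑2,5‑dien‑1‑yl]propyl (2S)‑2‑methoxy‑2‑phenylacetate | C=CCC1=C[C@](OC)([C@@H](C)[C@H](OC(=O)[C@@H](OC)c2ccccc2)c2ccc(OC)c(OC)c2)C(OC)=CC1=O
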